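**Retrosynthetic overview**

- The strategy rests on ring A: counted from the acyl-bearing carbon C1', it carries OH on C2' and OMe on C6' flanking C1' and a second OH on C4' para to it. These three different oxygens map onto a ketene carbonyl carbon, the methoxy carbon of an ynol ether and the alkoxy carbon of a 3-alkoxycyclobutenone.
- Ring A is disconnected at C1'–C2' and C5'–C6' by a cyclobutenone–methoxyalkyne benzannulation. It delivers the C2' phenol, the C6' methyl ether and a C4' allyl ether directly, with the ketone carbon held as a silylated carbinol. Desilylation, oxidation and deallylation finish the synthesis.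
- The methoxyalkyne comes from the trans cyclohexene aldehyde by addition of lithium methoxyacetylide and silylation. The cyclobutenone comes from 3-ethoxycyclobut-2-en-1-one by alkoxy exchange with allyl alcohol.
- The aldehyde comes from an amine-catalysed enantioselective Diels–Alder reaction of myrcene with cinnamaldehyde, which forms the cyclohexene ring and sets both stereocentres (C1 acyl-bearing, C6 phenyl-bearing).
- Ring order: cyclohexene ring first, ring A last.

Key step: step 5

Remark: the carbinol carbon created in step 2 is carried as a mixture of both epimers because it ends as the ketone carbon. The sense of induction in step 1 is assigned from the usual face-shielding model of the amine catalyst.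

**Step 1**
Reactants: 1 myrcene; 2 (E)-cinnamaldehyde
Product: 3 (1R,6R)-4-(4-methylpent-3-en-1-yl)-6-phenylcyclohex-3-ene-1-carbaldehyde
Conditions: 1 (3 equiv), (R)-2-{bis[3,5-bis(trifluoromethyl)phenyl](triethylsilyloxy)methyl}pyrrolidine (10 mol%), HClO4 (10 mol%), H2O, rt
Reagents that add atoms: none
Why: Iminium-catalysed Diels–Alder reaction, in which the 2-substituted diene should add with para orientation, the E-alkene fixes the trans relationship of C1 and C6, and the bulky diaryl(silyloxy)methyl group of the R catalyst shields the Si face of Cα and Cβ so that bonding on the Re face should set both centres as R.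

**Step 2**
Reactants: 3 (1R,6R)-4-(4-methylpent-3-en-1-yl)-6-phenylcyclohex-3-ene-1-carbaldehyde; 4 chloroacetaldehyde dimethyl acetal
Product: 6 3-methoxy-1-[(1R,6R)-4-(4-methylpent-3-en-1-yl)-6-phenylcyclohex-3-en-1-yl]prop-2-yn-1-ol (both carbinol epimers), via lithium methoxyacetylide 5 (not isolated)
Conditions: 4 (1.3 equiv), LiNEt2 (3.9 equiv, from Et2NH and n-BuLi), THF, 0 °C; then 3, −78 to −40 °C; aq. NaHCO3
Reagents that add atoms: none
Why: LiNEt2 eliminates methanol and then HCl from 4 and deprotonates the resulting methoxyacetylene to acetylide 5, which should add to the aldehyde at −78 °C faster than it enolises it (acetylide 1,2-addition); the unselective carbinol centre is harmless because it is oxidised in step 7, and C1 stays trans because that is also the thermodynamic arrangement.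

**Step 3**
Reactants: 6 3-methoxy-1-[(1R,6R)-4-(4-methylpent-3-en-1-yl)-6-phenylcyclohex-3-en-1-yl]prop-2-yn-1-ol
Product: 7 tert-butyl{3-methoxy-1-[(1R,6R)-4-(4-methylpent-3-en-1-yl)-6-phenylcyclohex-3-en-1-yl]prop-2-yn-1-yloxy}dimethylsilane
Conditions: t-BuMe2SiCl, imidazole, DMF, rt; chromatography on Et3N-deactivated silica
Reagents that add atoms: tert-butyldimethylsilyl chloride, CC(C)(C)[Si](C)(C)Cl
Why: Silylation of the secondary propargylic alcohol under basic conditions should avoid the acid-triggered Meyer–Schuster-type rearrangement of the 3-hydroxy ynol ether to an unsaturated ester, and the silyl ether masks the hydroxyl during the thermal step.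

**Step 4**
Reactants: 8 3-ethoxycyclobut-2-en-1-one
Product: 9 3-(allyloxy)cyclobut-2-en-1-one
Conditions: allyl alcohol (solvent), camphor-10-sulfonic acid (5 mol%), 40 °C, EtOH stripped off with the alcohol and fresh alcohol added; Et3N quench
Reagents that add atoms: allyl alcohol, C=CCO
Why: Acid-catalysed alkoxy exchange of a vinylogous ester (addition–elimination at C3 of the O-protonated enone, the same pathway by which aqueous acid hydrolyses this enol ether) should be driven to the allyl ether by excess allyl alcohol and removal of ethanol, and the mild temperature avoids Claisen rearrangement of the allyl vinyl ether.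

**Step 5**
Reactants: 7 tert-butyl{3-methoxy-1-[(1R,6R)-4-(4-methylpent-3-en-1-yl)-6-phenylcyclohex-3-en-1-yl]prop-2-yn-1-yloxy}dimethylsilane; 9 3-(allyloxy)cyclobut-2-en-1-one
Product: 14 5-(allyloxy)-2-{(tert-butyldimethylsilyloxy)[(1R,6R)-4-(4-methylpent-3-en-1-yl)-6-phenylcyclohex-3-en-1-yl]methyl}-3-methoxyphenol, via vinylketene 10 (not isolated), via vinylcyclobutenone 11 (not isolated), via dienylketene 12 (not isolated), via cyclohexadienone 13 (not isolated)
Conditions: 9 (2 equiv), toluene, 80 to 110 °C, sealed tube under Ar; then K2CO3, MeOH, rt (returns any phenol acylated by the ketene)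
Reagents that add atoms: none
Why: On heating, 9 should open by four-electron electrocyclic ring opening to vinylketene 10, whose ketene C=C adds [2+2] to the electron-rich triple bond of 7 to give 4-vinylcyclobutenone 11; a second four-electron opening gives dienylketene 12, which closes to cyclohexadienone 13 and enolises to phenol 14. The closest known reaction type is the Danheiser benzannulation of cyclobutenones with 1-alkoxyalkynes; here the 3-alkoxy (vinylogous ester) cyclobutenone is expected to make the first ring opening the slow event. Ring A is closed by thermal six-electron electrocyclisation of 12 between the ketene carbon C2' and the terminal CH2 (C3'), after the [2+2] addition has made the new skeletal bonds C1'–C2' and C5'–C6'. No stereocentre is created: C1 and C6 of the cyclohexene and the carbinol carbon are spectators. The step needs the regiochemistry in which the ketene carbonyl carbon bonds to the alkyne carbon remote from oxygen, and the polarisation of the ynol ether secures it, so that OH and OMe flank the side chain and the allyloxy group sits para. The methoxy group cannot be lost by retro-ene fragmentation, the trisubstituted alkenes are far poorer ketene partners than the ynol ether, and the temperature stays below that of allyl ether Claisen rearrangement.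

**Step 6**
Reactants: 14 5-(allyloxy)-2-{(tert-butyldimethylsilyloxy)[(1R,6R)-4-(4-methylpent-3-en-1-yl)-6-phenylcyclohex-3-en-1-yl]methyl}-3-methoxyphenol
Product: 15 5-(allyloxy)-2-{hydroxy[(1R,6R)-4-(4-methylpent-3-en-1-yl)-6-phenylcyclohex-3-en-1-yl]methyl}-3-methoxyphenol
Conditions: Bu4NF, THF, 0 °C to rt; pH 7 phosphate buffer work-up; used at once
Reagents that add atoms: none
Why: Fluoride attacks silicon and releases the benzylic alkoxide (silyl ether cleavage), while the basic medium and neutral work-up should keep the electron-rich o-hydroxybenzylic alcohol from ionising.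

**Step 7**
Reactants: 15 5-(allyloxy)-2-{hydroxy[(1R,6R)-4-(4-methylpent-3-en-1-yl)-6-phenylcyclohex-3-en-1-yl]methyl}-3-methoxyphenol
Product: 16 [4-(allyloxy)-2-hydroxy-6-methoxyphenyl][(1R,6R)-4-(4-methylpent-3-en-1-yl)-6-phenylcyclohex-3-en-1-yl]methanone
Conditions: activated MnO2 (excess), CH2Cl2, rt
Reagents that add atoms: none
Why: MnO2 oxidises benzylic alcohols selectively and should leave the isolated alkenes and the allyl ether alone; both carbinol epimers converge on one ketone, stabilised by the hydrogen bond from the C2' hydroxyl, and C1 next to the new carbonyl keeps the trans (diequatorial, thermodynamically preferred) arrangement.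

**Step 8**
Reactants: 16 [4-(allyloxy)-2-hydroxy-6-methoxyphenyl][(1R,6R)-4-(4-methylpent-3-en-1-yl)-6-phenylcyclohex-3-en-1-yl]methanone
Product: 17 (2,4-dihydroxy-6-methoxyphenyl)[(1R,6R)-4-(4-methylpent-3-en-1-yl)-6-phenylcyclohex-3-en-1-yl]methanone
Conditions: Pd(PPh3)4 (5 mol%), morpholine, THF, rt; aq. NH4Cl
Reagents that add atoms: none
Why: Tsuji–Trost deallylation, in which Pd(PPh3)4 (zerovalent palladium) ionises the aryl allyl ether to a π-allyl complex and the C4' phenoxide and morpholine captures the allyl group, while the unactivated alkenes, the ketone and the methyl ether should be inert.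

**Compound list**

1 | myrcene (7-methyl-3-methyleneocta-1,6-diene) | C=CC(=C)CCC=C(C)C | starting material
2 | (E)-cinnamaldehyde | O=C/C=C/c1ccccc1 | starting material
3 | (1R,6R)-4-(4-methylpent-3-en-1-yl)-6-phenylcyclohex-3-ene-1-carbaldehyde (trans) | O=C[C@@H]1CC=C(CCC=C(C)C)C[C@H]1c1ccccc1 | intermediate
4 | chloroacetaldehyde dimethyl acetal (2-chloro-1,1-dimethoxyethane) | COC(CCl)OC | starting material
5 | lithium methoxyacetylide | COC#C[Li] | intermediate
6 | 3-methoxy-1-[(1R,6R)-4-(4-methylpent-3-en-1-yl)-6-phenylcyclohex-3-en-1-yl]prop-2-yn-1-ol (both carbinol epimers) | COC#CC(O)[C@@H]1CC=C(CCC=C(C)C)C[C@H]1c1ccccc1 | intermediate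
7 | tert-butyl{3-methoxy-1-[(1R,6R)-4-(4-methylpent-3-en-1-yl)-6-phenylcyclohex-3-en-1-yl]prop-2-yn-1-yloxy}dimethylsilane (both carbinol epimers) | COC#CC(O[Si](C)(C)C(C)(C)C)[C@@H]1CC=C(CCC=C(C)C)C[C@H]1c1ccccc1 | intermediate
8 | 3-ethoxycyclobut-2-en-1-one | CCOC1=CC(=O)C1 | starting material
9 | 3-(allyloxy)cyclobut-2-en-1-one | C=CCOC1=CC(=O)C1 | intermediate
10 | 3-(allyloxy)buta-1,3-dien-1-one (vinylketene) | C=CCOC(=C)C=C=O | intermediate
11 | 4-[1-(allyloxy)vinyl]-3-methoxy-2-{(tert-butyldimethylsilyloxy)[(1R,6R)-4-(4-methylpent-3-en-1-yl)-6-phenylcyclohex-3-en-1-yl]methyl}cyclobut-2-en-1-one | O=C1C(C(O[Si](C)(C)C(C)(C)C)[C@@H]2CC=C(CCC=C(C)C)C[C@H]2c3ccccc3)=C(OC)C1C(=C)OCC=C | intermediate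
12 | 5-(allyloxy)-3-methoxy-2-{(tert-butyldimethylsilyloxy)[(1R,6R)-4-(4-methylpent-3-en-1-yl)-6-phenylcyclohex-3-en-1-yl]methyl}hexa-1,3,5-trien-1-one (dienylketene, ketene and vinyl groups cis) | O=C=C(C(O[Si](C)(C)C(C)(C)C)[C@@H]1CC=C(CCC=C(C)C)C[C@H]1c1ccccc1)/C(OC)=C\C(=C)OCC=C | intermediate
13 | 5-(allyloxy)-3-methoxy-2-{(tert-butyldimethylsilyloxy)[(1R,6R)-4-(4-methylpent-3-en-1-yl)-6-phenylcyclohex-3-en-1-yl]methyl}cyclohexa-2,4-dien-1-one | O=C1CC(OCC=C)=CC(OC)=C1C(O[Si](C)(C)C(C)(C)C)[C@@H]2CC=C(CCC=C(C)C)C[C@H]2c3ccccc3 | intermediate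
14 | 5-(allyloxy)-2-{(tert-butyldimethylsilyloxy)[(1R,6R)-4-(4-methylpent-3-en-1-yl)-6-phenylcyclohex-3-en-1-yl]methyl}-3-methoxyphenol (both carbinol epimers) | COc1cc(OCC=C)cc(O)c1C(O[Si](C)(C)C(C)(C)C)[C@@H]1CC=C(CCC=C(C)C)C[C@H]1c1ccccc1 | intermediate
15 | 5-(allyloxy)-2-{hydroxy[(1R,6R)-4-(4-methylpent-3-en-1-yl)-6-phenylcyclohex-3-en-1-yl]methyl}-3-methoxyphenol (both carbinol epimers) | COc1cc(OCC=C)cc(O)c1C(O)[C@@H]1CC=C(CCC=C(C)C)C[C@H]1c1ccccc1 | intermediate
16 | [4-(allyloxy)-2-hydroxy-6-methoxyphenyl][(1R,6R)-4-(4-methylpent-3-en-1-yl)-6-phenylcyclohex-3-en-1-yl]methanone | COc1cc(OCC=C)cc(O)c1C(=O)[C@@H]1CC=C(CCC=C(C)C)C[C@H]1c1ccccc1 | intermediate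
17 | (2,4-dihydroxy-6-methoxyphenyl)[(1R,6R)-4-(4-methylpent-3-en-1-yl)-6-phenylcyclohex-3-en-1-yl]methanone | COc1cc(O)cc(O)c1C(=O)[C@@H]1CC=C(CCC=C(C)C)C[C@H]1c1ccccc1 | target

**Step count**

Total steps: 8. Longest linear sequence: 7 (steps 1, 2, 3, 5, 6, 7, 8); step 4 is a one-step side branch.

**Steps most likely to fail**

Step 5. The donor-stabilised cyclobutenone may open too slowly at temperatures the allyl vinyl ether tolerates. Ketene dimerisation or Claisen rearrangement may then outrun the [2+2] addition at the hindered alkyne carbon. The fallback builds ring A from a preformed arene; it sets out from aldehyde 3 and returns at target 17. Commercial 5-methoxyresorcinol is converted with MeOCH2Cl and i-Pr2NEt into 1-methoxy-3,5-bis(methoxymethoxy)benzene F1. NBS in CH2Cl2 at low temperature brominates between the methoxy and one methoxymethoxy group to give 2-bromo-1-methoxy-3,5-bis(methoxymethoxy)benzene F2; the symmetrical 4-bromo isomer would have to be removed by chromatography. Bromine–lithium exchange with n-BuLi in THF at −78 °C and addition to 3 should give [2-methoxy-4,6-bis(methoxymethoxy)phenyl][(1R,6R)-4-(4-methylpent-3-en-1-yl)-6-phenylcyclohex-3-en-1-yl]methanol F3. Dess–Martin periodinane with NaHCO3 should give [2-methoxy-4,6-bis(methoxymethoxy)phenyl][(1R,6R)-4-(4-methylpent-3-en-1-yl)-6-phenylcyclohex-3-en-1-yl]methanone F4. Dilute HCl in MeOH then removes both methoxymethyl groups to give 17.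

Step 1. The β-aryl enal may react too slowly with an unactivated acyclic diene under amine catalysis, and facial discrimination may be incomplete. The fallback uses a covalently bound chiral auxiliary and a Lewis acid; it sets out from myrcene 1 and returns at aldehyde 3. (R)-4-Benzyloxazolidin-2-one is N-acylated (n-BuLi, cinnamoyl chloride) to (R)-4-benzyl-3-[(E)-3-phenylprop-2-enoyl]oxazolidin-2-one F5. Et2AlCl-promoted Diels–Alder reaction with 1 in CH2Cl2 at −20 °C follows; the chelated s-cis imide should be attacked on the face opposite the benzyl group, the Cα-Re face for the R auxiliary. This should give (R)-4-benzyl-3-{[(1R,6R)-4-(4-methylpent-3-en-1-yl)-6-phenylcyclohex-3-en-1-yl]carbonyl}oxazolidin-2-one F6. LiBH4 reduction releases the auxiliary and gives [(1R,6R)-4-(4-methylpent-3-en-1-yl)-6-phenylcyclohex-3-en-1-yl]methanol F7, and Dess–Martin oxidation gives 3.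

Step 7. The free o-hydroxybenzylic carbinol on the electron-rich ring may ionise to an o-quinone methide, and the free phenol may be oxidised on the MnO2 surface. The fallback caps the phenol before the carbinol is unveiled; it sets out from phenol 14 and returns at target 17. Allyl bromide and K2CO3 in DMF should give the bis(allyl ether) {[2,4-bis(allyloxy)-6-methoxyphenyl][(1R,6R)-4-(4-methylpent-3-en-1-yl)-6-phenylcyclohex-3-en-1-yl]methoxy}(tert-butyl)dimethylsilane F8. Bu4NF gives [2,4-bis(allyloxy)-6-methoxyphenyl][(1R,6R)-4-(4-methylpent-3-en-1-yl)-6-phenylcyclohex-3-en-1-yl]methanol F9, which has no free ortho hydroxyl. Dess–Martin periodinane with NaHCO3 gives [2,4-bis(allyloxy)-6-methoxyphenyl][(1R,6R)-4-(4-methylpent-3-en-1-yl)-6-phenylcyclohex-3-en-1-yl]methanone F10. Pd(PPh3)4 with morpholine then removes both allyl groups to give 17.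

**Further compounds**

F1 | step 5 | 1-methoxy-3,5-bis(methoxymethoxy)benzene | COCOc1cc(OC)cc(OCOC)c1
F2 | step 5 | 2-bromo-1-methoxy-3,5-bis(methoxymethoxy)benzene | COCOc1cc(OC)c(Br)c(OCOC)c1
F3 | step 5 | [2-methoxy-4,6-bis(methoxymethoxy)phenyl][(1R,6R)-4-(4-methylpent-3-en-1-yl)-6-phenylcyclohex-3-en-1-yl]methanol | COCOc1cc(OC)c(C(O)[C@@H]2CC=C(CCC=C(C)C)C[C@H]2c3ccccc3)c(OCOC)c1
F4 | step 5 | [2-methoxy-4,6-bis(methoxymethoxy)phenyl][(1R,6R)-4-(4-methylpent-3-en-1-yl)-6-phenylcyclohex-3-en-1-yl]methanone | COCOc1cc(OC)c(C(=O)[C@@H]2CC=C(CCC=C(C)C)C[C@H]2c3ccccc3)c(OCOC)c1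
F5 | step 1 | (R)-4-benzyl-3-[(E)-3-phenylprop-2-enoyl]oxazolidin-2-one | O=C(/C=C/c1ccccc1)N1[C@H](Cc2ccccc2)COC1=O
F6 | step 1 | (R)-4-benzyl-3-{[(1R,6R)-4-(4-methylpent-3-en-1-yl)-6-phenylcyclohex-3-en-1-yl]carbonyl}oxazolidin-2-one | O=C([C@@H]1CC=C(CCC=C(C)C)C[C@H]1c1ccccc1)N1[C@H](Cc2ccccc2)COC1=O
F7 | step 1 | [(1R,6R)-4-(4-methylpent-3-en-1-yl)-6-phenylcyclohex-3-en-1-yl]methanol | OC[C@@H]1CC=C(CCC=C(C)C)C[C@H]1c1ccccc1
F8 | step 7 | {[2,4-bis(allyloxy)-6-methoxyphenyl][(1R,6R)-4-(4-methylpent-3-en-1-yl)-6-phenylcyclohex-3-en-1-yl]methoxy}(tert-butyl)dimethylsilane | COc1cc(OCC=C)cc(OCC=C)c1C(O[Si](C)(C)C(C)(C)C)[C@@H]1CC=C(CCC=C(C)C)C[C@H]1c1ccccc1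
F9 | step 7 | [2,4-bis(allyloxy)-6-methoxyphenyl][(1R,6R)-4-(4-methylpent-3-en-1-yl)-6-phenylcyclohex-3-en-1-yl]methanol | COc1cc(OCC=C)cc(OCC=C)c1C(O)[C@@H]1CC=C(CCC=C(C)C)C[C@H]1c1ccccc1
F10 | step 7 | [2,4-bis(allyloxy)-6-methoxyphenyl][(1R,6R)-4-(4-methylpent-3-en-1-yl)-6-phenylcyclohex-3-en-1-yl]methanone | COc1cc(OCC=C)cc(OCC=C)c1C(=O)[C@@H]1CC=C(CCC=C(C)C)C[C@H]1c1ccccc1
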